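**Strategy.** Ring A is cut at C1–C10 and C4–C5. The silyl dienol ether of methyl 3-oxopent-4-enoate supplies C1–C4 of ring A together with the C3 oxygen and the ester carbon C19. The mono-ketal of 2,6-dimethylbenzoquinone supplies all of ring B: the quaternary, methylated C10, the C9 carbonyl, the C7=C8 double bond and its C8 methyl. One titanium–binaphthol-catalysed Diels–Alder reaction joins these achiral partners, closes ring A, forms both ring bonds and fixes C10, from which C4, C5, C9 and C3 are later set by substrate control. The precursors are the symmetric dienone ketal 2 and the (Z)-configured TBS dienol ether 7.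

Key step: step 5

Remark 1: labdane numbering is used (C17 on C8, C18 equatorial and C19 axial on C4, C20 on C10); "syn" and "anti" refer to the C20 methyl.
Remark 2: the sense of induction of the titanium catalyst is assumed; (R)-1,1′-bi-2-naphthol is written, and the (S)-ligand would be used if adduct 8 proved antipodal.
Remark 3: the (Z)-diene reacting endo places H4, H5 and C20 on one face of 8; only C10 is carried to the target, C4 and C5 are reset in steps 7 and 8.

Step 1
Reactants: 1 4-methoxy-2,6-dimethylphenol
Product: 2 4,4-dimethoxy-2,6-dimethylcyclohexa-2,5-dien-1-one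
Conditions: PhI(OAc)2, MeOH, 0 °C
Reagents that add atoms: methanol, CO
Why: Hypervalent-iodine oxidative dearomatisation of the electron-rich phenol with capture of methanol at the methoxy-bearing para carbon is the standard entry to p-quinone monoketals and forms no stereocentre.

Step 2
Reactants: 3 methyl acetate; 4 acrolein
Product: 5 methyl 3-hydroxypent-4-enoate (racemic)
Conditions: LiN(iPr)2, THF, −78 °C; then 4; aq. NH4Cl
Reagents that add atoms: none
Why: Aldol addition of the lithium ester enolate to acrolein occurs 1,2 at low temperature; the racemic carbinol centre is destroyed in step 3.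

Step 3
Reactants: 5 methyl 3-hydroxypent-4-enoate
Product: 6 methyl 3-oxopent-4-enoate
Conditions: Dess–Martin periodinane, NaHCO3, CH2Cl2, 0 °C
Reagents that add atoms: none
Why: Dess–Martin oxidation under buffered, non-aqueous conditions should give the polymerisation-prone vinyl β-keto ester, which is used at once.

Step 4
Reactants: 6 methyl 3-oxopent-4-enoate
Product: 7 methyl (2Z)-3-(tert-butyldimethylsilyloxy)penta-2,4-dienoate
Conditions: TBSOTf, Et3N, CH2Cl2, −78 → 0 °C
Reagents that add atoms: tert-butyldimethylsilyl triflate, CC(C)(C)[Si](C)(C)OS(=O)(=O)C(F)(F)F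
Why: Soft enolisation and O-silylation of the hydrogen-bonded cis-enol of the β-keto ester should give the 2-silyloxydiene with the ester on the outer (Z) position, the geometry that can reach the s-cis conformation.

Step 5
Reactants: 2 4,4-dimethoxy-2,6-dimethylcyclohexa-2,5-dien-1-one; 7 methyl (2Z)-3-(tert-butyldimethylsilyloxy)penta-2,4-dienoate
Product: 8 endo cycloadduct (cis-fused; C2=C3 TBS enol ether; C4 CO2Me anti; H5 syn; C6 dimethyl ketal; C7=C8 with C8 methyl; C9 ketone; C10 methyl)
Conditions: (R)-1,1′-bi-2-naphthol (20 mol %), TiCl2(OiPr)2 (20 mol %), 4 Å MS, CH2Cl2, −30 → 0 °C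
Reagents that add atoms: none
Why: Coordination of the chiral titanium Lewis acid to the only carbonyl of 2 (C9) makes C5 the most electrophilic carbon, so the concerted but asynchronous [4+2] cycloaddition joins C5 to the silyloxy-activated, ester-bearing diene terminus (C4) slightly ahead of C10 to the CH2 terminus (C1); the closest known reaction type is the binaphthol–titanium-catalysed Diels–Alder reaction of quinone monoketals with 2-silyloxydienes. Ring A is closed as a six-membered carbocycle by intermolecular cycloaddition that is suprafacial on both partners. C10 is set by the catalyst, which must choose between the two enantiomeric modes of approach to the symmetric dienone (its two C=C bonds are equivalent, each with two enantiotopic faces); C5 follows from suprafacial addition (H5 syn to C20, cis fusion); C4 follows from the endo transition state of the (Z)-diene (ester anti to C20) and is of no consequence because it is planarised later. Regioselectivity is required and is secured by the single carbonyl of 2 acting together with the C3 silyloxy group of 7, endo selectivity by secondary overlap with the titanium-bound carbonyl, and no site selectivity is needed because both C=C bonds of 2 are equivalent. The TBS enol ether is chosen over a TMS ether so that diene and adduct survive the Lewis acid and chromatography.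

Step 6
Reactants: 8 endo cycloadduct
Product: 9 cis-fused 3,6,9-trioxo 19-methyl ester (C4 epimers and enol)
Conditions: 2 M HCl, THF, 23 °C
Reagents that add atoms: water, O
Why: Acid hydrolysis of the dimethyl ketal and of the silyl enol ether unmasks the C6 ketone (ene-dione) and the C3 β-keto ester, while the quaternary C10 blocks aromatisation and is untouched.

Step 7
Reactants: 9 cis-fused 3,6,9-trioxo 19-methyl ester
Product: 10 bis(silyl enol ether) (C3=C4 and C5=C6 TBS enol ethers; C7=C8; C9 ketone)
Conditions: TBSOTf (2.5 equiv), Et3N (4 equiv), CH2Cl2, −78 → 0 °C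
Reagents that add atoms: tert-butyldimethylsilyl triflate, CC(C)(C)[Si](C)(C)OS(=O)(=O)C(F)(F)F
Why: Soft enolisation and silylation take the β-keto ester to its C3 silyl enol ether and the C6 ketone, whose only α-hydrogen is H5, to the C5=C6 dienol ether, so that C4 and C5 are both planar and C10 is the only stereocentre left.

Step 8
Reactants: 10 bis(silyl enol ether)
Product: 12 trans-fused 3,6,9-trioxo 19-methyl ester with C4 methyl (H5 anti; CO2Me syn; C18 methyl anti), via C6 silyl dienol ether 11 (not isolated)
Conditions: Bu4N[Ph3SiF2] (1.05 equiv), MeI (5 equiv), THF, −40 → 0 °C; then 1 M HCl, THF, 0 °C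
Reagents that add atoms: iodomethane, CI
Why: Fluoride-triggered enolate alkylation: fluoride should cleave only the far more labile silyl group of the doubly stabilised β-keto ester enolate, which is C-methylated at C4 anti to the axial C10 methyl (the classical outcome for 3-oxo-4-carboxylates, here independent of the ring fusion because C5 is sp2), placing the ester syn to C20; acid then hydrolyses the C6 dienol ether with protonation of C5 anti to the axial ester and C20, giving the trans fusion.

Step 9
Reactants: 12 trans-fused 3,6,9-trioxo 19-methyl ester with C4 methyl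
Product: 14 19,6-lactone 3,9-dione (lactone oxygen on C6 syn; C7=C8–C9=O enone), via 6-hydroxy ester 13 (not isolated)
Conditions: NaBH4 (1.0 equiv), CeCl3·7H2O, MeOH, −78 °C; then TsOH (cat.), CH2Cl2, 23 °C
Reagents that add atoms: none
Why: Luche reduction should take the more accessible conjugated C6 carbonyl 1,2 from the face of H5 (C9 is flanked by the quaternary C10 and the C8 methyl, C3 is saturated), so the new C6 alkoxide is syn-axial to the C19 ester and closes the γ-lactone; the C6 centre is removed in step 10.

Step 10
Reactants: 14 19,6-lactone 3,9-dione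
Product: 16 methyl 3,9-dioxo 7-en-19-oate (C6 now CH2), via enone acid 15 (not isolated)
Conditions: Zn dust, AcOH, 70 °C; then Me3SiCHN2, PhMe/MeOH, 0 °C
Reagents that add atoms: (trimethylsilyl)diazomethane, C[Si](C)(C)C=[N+]=[N-]
Why: Zinc reduction of a vinylogous α-acyloxy ketone expels the C6 carboxylate, the dienol ketonises to the conjugated C7=C8–C9=O enone whichever end is protonated first, and the freed C19 acid is re-esterified without touching a stereocentre.

Step 11
Reactants: 16 methyl 3,9-dioxo 7-en-19-oate
Product: 17 C3 ethylene ketal of 16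
Conditions: Me3SiOCH2CH2OSiMe3, Me3SiOTf (5 mol %), CH2Cl2, −78 → −20 °C
Reagents that add atoms: 1,2-bis(trimethylsilyloxy)ethane, C[Si](C)(C)OCCO[Si](C)(C)C
Why: Silyl-triflate-catalysed acetalisation at low temperature protects the saturated C3 ketone selectively because the hindered, conjugated C9 ketone does not react.

Step 12
Reactants: 17 C3 ethylene ketal
Product: 18 7,9(11)-diene (exocyclic C9=C11 methylene)
Conditions: Ph3PCH3Br, KOtBu, PhMe, 90 °C
Reagents that add atoms: methyltriphenylphosphonium bromide, C[P+](c1ccccc1)(c1ccccc1)c1ccccc1.[Br-]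
Why: Wittig methylenation with salt-free ylide at elevated temperature is the usual answer to a hindered, non-enolisable ketone, and the ester and dioxolane are inert.

Step 13
Reactants: 18 7,9(11)-diene
Product: 20 C11 primary alcohol (H9 anti; C7=C8 retained), via C11 borane 19 (not isolated)
Conditions: 9-BBN-H, THF, 0 → 40 °C; then NaOH, H2O2, 0 °C
Reagents that add atoms: hydrogen peroxide, OO
Why: Hydroboration–oxidation: 9-BBN adds only to the terminal 1,1-disubstituted alkene, boron to C11 and hydrogen to C9 from the face opposite the axial C10 methyl, which sets H9 anti to C20 with the side-chain carbon equatorial.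

Step 14
Reactants: 20 C11 primary alcohol
Product: 21 C11 aldehyde
Conditions: Dess–Martin periodinane, NaHCO3, CH2Cl2, 0 °C
Reagents that add atoms: none
Why: Buffered Dess–Martin oxidation should give the β,γ-unsaturated aldehyde without epimerising C9 or moving the double bond; it is used crude.

Step 15
Reactants: 21 C11 aldehyde
Product: 22 C9 vinyl compound (C11=C12; C3 ketal; C19 ester)
Conditions: Ph3PCH3Br, KN(SiMe3)2, THF, −78 → 0 °C
Reagents that add atoms: methyltriphenylphosphonium bromide, C[P+](c1ccccc1)(c1ccccc1)c1ccccc1.[Br-]
Why: Wittig methylenation at low temperature adds the ylide to the aldehyde much faster than it enolises it, so C9 is retained.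

Step 16
Reactants: 22 C9 vinyl compound
Product: 23 C9 vinyl 3-ketone 19-methyl ester
Conditions: 1 M HCl, THF, 40 °C
Reagents that add atoms: water, O
Why: Acid-catalysed acetal hydrolysis releases the C3 ketone while the isolated alkenes and the hindered ester do not react.

Step 17
Reactants: 23 C9 vinyl 3-ketone 19-methyl ester
Product: 25 3,19-diol with C9 vinyl (3-OH axial, anti to C19 and C20), via 3-hydroxy ester 24 (not isolated)
Conditions: LiBH(s-Bu)3, THF, −78 °C; then LiAlH4, 0 → 50 °C; NaOH, H2O
Reagents that add atoms: none
Why: Hydride reduction: the bulky borohydride attacks the 4,4-disubstituted C3 ketone along the equatorial trajectory and gives the axial alcohol, and LiAlH4 then reduces the hindered axial ester, at a stage where no enone or second ester is present.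

Step 18
Reactants: 26 methyl acetoacetate
Product: 27 methyl (2E)-3-(trifluoromethylsulfonyloxy)but-2-enoate
Conditions: Tf2O, aq. Me4NOH, hexanes, 5 °C
Reagents that add atoms: triflic anhydride, O=S(=O)(OS(=O)(=O)C(F)(F)F)C(F)(F)F
Why: O-Triflation of the β-keto ester enolate with a non-coordinating ammonium counter-ion should give the (E)-enol triflate (triflate anti to the ester), the geometry needed for the 13E alkene.

Step 19
Reactants: 25 3,19-diol with C9 vinyl; 27 methyl (2E)-3-(trifluoromethylsulfonyloxy)but-2-enoate
Product: 29 methyl 3,19-dihydroxylabda-7,13E-dien-15-oate, via C12 borane 28 (not isolated)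
Conditions: 9-BBN-H (3.5 equiv), THF, 23 °C; then 27, PdCl2(dppf) (5 mol %), AsPh3, K3PO4 (aq.), DMF, 23 → 40 °C
Reagents that add atoms: none
Why: B-alkyl Suzuki–Miyaura coupling: 9-BBN hydroborates only the monosubstituted vinyl group (the hydroxyls are merely borylated and freed on work-up), and palladium couples the primary alkylborane with the enol triflate with retention of its geometry, forming C12–C13.

Step 20
Reactants: 29 methyl 3,19-dihydroxylabda-7,13E-dien-15-oate
Product: 30 3,19-dihydroxylabda-7,13E-dien-15-oic acid
Conditions: LiOH, THF/MeOH/H2O, 45 °C; then 1 M HCl to pH 3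
Reagents that add atoms: lithium hydroxide, [Li+].[OH-]
Why: Saponification of the only ester present leaves the alkenes and stereocentres untouched.

Step 21
Reactants: 30 3,19-dihydroxylabda-7,13E-dien-15-oic acid
Product: 31 target, 19-acetoxy-3-hydroxylabda-7,13E-dien-15-oic acid
Conditions: Ac2O (1.5 equiv), pyridine, 0 → 23 °C; aq. NaHCO3
Reagents that add atoms: acetic anhydride, CC(=O)OC(C)=O
Why: Selective acylation: the primary C19 hydroxyl is acetylated without DMAP whereas the axial C3 hydroxyl next to the quaternary C4 is too hindered, and the mixed anhydride at the acid is hydrolysed in the bicarbonate work-up.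

**Compound list**

1 | 4-methoxy-2,6-dimethylphenol | COc1cc(C)c(O)c(C)c1 | starting material
2 | 4,4-dimethoxy-2,6-dimethylcyclohexa-2,5-dien-1-one | COC1(OC)C=C(C)C(=O)C(C)=C1 | intermediate
3 | methyl acetate | COC(C)=O | starting material
4 | acrolein | C=CC=O | starting material
5 | methyl 3-hydroxypent-4-enoate (racemic) | COC(=O)CC(O)C=C | intermediate
6 | methyl 3-oxopent-4-enoate | COC(=O)CC(=O)C=C | intermediate
7 | methyl (2Z)-3-(tert-butyldimethylsilyloxy)penta-2,4-dienoate | COC(=O)/C=C(\O[Si](C)(C)C(C)(C)C)C=C | intermediate
8 | endo cycloadduct, cis-fused, C2=C3 TBS enol ether, C6 dimethyl ketal, C9 enone | COC(=O)[C@@H]1[C@@H]2C(OC)(OC)C=C(C)C(=O)[C@]2(C)CC=C1O[Si](C)(C)C(C)(C)C | intermediate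
9 | cis-fused 3,6,9-trioxo 19-methyl ester (C4 not defined) | COC(=O)C1[C@@H]2C(=O)C=C(C)C(=O)[C@]2(C)CCC1=O | intermediate
10 | bis(silyl enol ether), C3=C4 and C5=C6 | COC(=O)C1=C(O[Si](C)(C)C(C)(C)C)CC[C@@]2(C)C(=O)C(C)=CC(O[Si](C)(C)C(C)(C)C)=C12 | intermediate
11 | C4-methylated C6 silyl dienol ether | COC(=O)[C@@]1(C)C2=C(O[Si](C)(C)C(C)(C)C)C=C(C)C(=O)[C@]2(C)CCC1=O | intermediate (not isolated)
12 | trans-fused 3,6,9-trioxo 19-methyl ester with C4 methyl | COC(=O)[C@@]1(C)[C@H]2C(=O)C=C(C)C(=O)[C@]2(C)CCC1=O | intermediate
13 | 6-hydroxy 3,9-dioxo 19-methyl ester (6-OH syn) | COC(=O)[C@@]1(C)[C@H]2[C@@H](O)C=C(C)C(=O)[C@]2(C)CCC1=O | intermediate (not isolated)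
14 | 19,6-lactone 3,9-dione | O=C3[C@@]1(C)[C@H]2[C@@H](O3)C=C(C)C(=O)[C@]2(C)CCC1=O | intermediate
15 | 3,9-dioxo 7-en-19-oic acid | OC(=O)[C@@]1(C)[C@H]2CC=C(C)C(=O)[C@]2(C)CCC1=O | intermediate (not isolated)
16 | methyl 3,9-dioxo 7-en-19-oate | COC(=O)[C@@]1(C)[C@H]2CC=C(C)C(=O)[C@]2(C)CCC1=O | intermediate
17 | C3 ethylene ketal of 16 | COC(=O)[C@@]1(C)[C@H]2CC=C(C)C(=O)[C@]2(C)CCC13OCCO3 | intermediate
18 | 7,9(11)-diene | COC(=O)[C@@]1(C)[C@H]2CC=C(C)C(=C)[C@]2(C)CCC13OCCO3 | intermediate
19 | C11 9-BBN borane | COC(=O)[C@@]1(C)[C@H]2CC=C(C)[C@@H](CB3C4CCCC3CCC4)[C@]2(C)CCC15OCCO5 | intermediate (not isolated)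
20 | C11 primary alcohol | COC(=O)[C@@]1(C)[C@H]2CC=C(C)[C@@H](CO)[C@]2(C)CCC13OCCO3 | intermediate
21 | C11 aldehyde | COC(=O)[C@@]1(C)[C@H]2CC=C(C)[C@@H](C=O)[C@]2(C)CCC13OCCO3 | intermediate
22 | C9 vinyl compound, C3 ketal | COC(=O)[C@@]1(C)[C@H]2CC=C(C)[C@@H](C=C)[C@]2(C)CCC13OCCO3 | intermediate
23 | C9 vinyl 3-ketone 19-methyl ester | COC(=O)[C@@]1(C)[C@H]2CC=C(C)[C@@H](C=C)[C@]2(C)CCC1=O | intermediate
24 | C9 vinyl 3-hydroxy (axial) 19-methyl ester | COC(=O)[C@@]1(C)[C@H]2CC=C(C)[C@@H](C=C)[C@]2(C)CC[C@@H]1O | intermediate (not isolated)
25 | 3,19-diol with C9 vinyl | OC[C@@]1(C)[C@H]2CC=C(C)[C@@H](C=C)[C@]2(C)CC[C@@H]1O | intermediate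
26 | methyl acetoacetate | COC(=O)CC(C)=O | starting material
27 | methyl (2E)-3-(trifluoromethylsulfonyloxy)but-2-enoate | COC(=O)/C=C(\C)OS(=O)(=O)C(F)(F)F | intermediate
28 | C12 9-BBN borane, both hydroxyls as 9-BBN borinates | C1CCC2CCCC1B2OC[C@@]3(C)[C@H]4CC=C(C)[C@@H](CCB5C6CCCC5CCC6)[C@]4(C)CC[C@@H]3OB7C8CCCC7CCC8 | intermediate (not isolated)
29 | methyl 3,19-dihydroxylabda-7,13E-dien-15-oate | OC[C@@]1(C)[C@H]2CC=C(C)[C@@H](CC/C(C)=C/C(=O)OC)[C@]2(C)CC[C@@H]1O | intermediate
30 | 3,19-dihydroxylabda-7,13E-dien-15-oic acid | OC[C@@]1(C)[C@H]2CC=C(C)[C@@H](CC/C(C)=C/C(=O)O)[C@]2(C)CC[C@@H]1O | intermediate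
31 | 19-acetoxy-3-hydroxylabda-7,13E-dien-15-oic acid | CC(=O)OC[C@@]1(C)[C@H]2CC=C(C)[C@@H](CC/C(C)=C/C(=O)O)[C@]2(C)CC[C@@H]1O | target

**Totals.** 21 steps in all. The longest linear sequence is 19 steps (steps 2–17 and 19–21, from methyl acetate and acrolein).

**Steps most likely to fail**

1. Step 5. The trisubstituted, ketal-flanked dienophile may react too slowly with the ester-deactivated diene. The Lewis acid may ionise the ketal or desilylate the diene, and the discrimination between the two enantiomeric approaches may be poor. Fallback: a stepwise, base-mediated double Michael annulation that sets out from 2 and the unsilylated keto ester 6. Cs2CO3 in CH2Cl2 with a cinchona-derived quaternary ammonium phase-transfer catalyst should add the β-keto ester carbon (C4) to C5 and then the resulting C10 enolate to the vinyl ketone (C1). This gives the cis-fused keto ester ketal F1, and aqueous HCl in THF brings the route back at 9.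

2. Step 8. Fluoride may cleave both silyl groups (leading to methylation at C5), the enolate may be O-methylated, or protonation of C5 may show poor facial control. Fallback: it sets out from 9 and reverses the order of events. The ring fusion is first equilibrated with DBU in THF to the trans-fused keto ester F2, the residual cis isomer being separated and recycled. Classical equatorial methylation with K2CO3 and MeI in acetone then returns the route at 12.

3. Step 12. Olefination of the very hindered C9 carbonyl may stall, or the basic ylide may deprotonate the enone at its γ-position. Fallback: it sets out from 17. Corey–Chaykovsky reaction with dimethylsulfonium methylide (Me3S+ I−, KN(SiMe3)2, THF) should attack C9 anti to C20 and give the vinyl spiro-epoxide F3. Hydrogenolysis with a zerovalent palladium catalyst (Pd2(dba)3·CHCl3, PBu3, HCO2H/Et3N, dioxane) delivers hydride to C9 with inversion and returns the route at 20, bypassing diene 18 and the hydroboration.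

**Further compounds**

F1 | step 5 | cis-fused 3,9-dioxo 6,6-dimethoxy 19-methyl ester (C4 not defined) | COC(=O)C1[C@@H]2C(OC)(OC)C=C(C)C(=O)[C@]2(C)CCC1=O
F2 | step 8 | trans-fused 3,6,9-trioxo 19-methyl ester without C4 methyl (C4 not defined) | COC(=O)C1[C@H]2C(=O)C=C(C)C(=O)[C@]2(C)CCC1=O
F3 | step 12 | C9 spiro-epoxide of 17 (9,11-epoxide, oxygen syn to C20) | COC(=O)[C@@]1(C)[C@H]2CC=C(C)[C@]3(CO3)[C@]2(C)CCC15OCCO5
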